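## Retrosynthetic overview

- Galbinic acid ⇐ fluoride desilylation of a doubly silylated precursor; the lactol stereocentre ⇐ catalytic dynamic kinetic O-silylation of the racemic, ring–chain-labile lactol (new step).
- Seven-membered depsidone lactone ⇐ ring expansion (acyl C→O shift) of a spiro-furanone cyclohexadienone ⇐ oxidative spirocyclisation of a 2,2'-dihydroxybenzophenone.
- Benzophenone ⇐ Friedel–Crafts union of a ring A salicylic acid and a ring B hydroxyphthalide at its only free ring carbon.
- Both fragments ⇐ methyl haematommate ⇐ methyl orsellinate ⇐ two molecules of methyl acetoacetate.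
- Ring order: benzene ring (used for ring A and ring B) → hydroxy-γ-lactone on ring B → spiro five-membered furanone → seven-membered dioxepinone.

Assumption: the lactol carbon racemises by ring–chain tautomerism in basic or protic media, so it is fixed only in step 10, released under weakly acidic fluoride at low temperature in step 11, and the product is kept cold in neutral aprotic solution; the sense of induction in step 10 is set by the choice of catalyst antipode and must be confirmed on 16.

## Route

Step 1
Reactants: 1 methyl acetoacetate (two molecules)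
Product: 3 methyl orsellinate (methyl 2,4-dihydroxy-6-methylbenzoate), via methyl 3,5,7-trioxooctanoate 2 (not isolated)
Conditions: NaH (1.0 eq), n-BuLi (1.0 eq), THF, 0 °C → reflux, 16 h; aq. HCl
Reagents that add atoms: none
Why: the acetoacetate dianion undergoes Claisen self-condensation through its terminal carbanion to triketo ester 2, which closes by intramolecular aldol condensation and enolises to the arene (biomimetic polyketide aromatisation).

Step 2
Reactants: 3 methyl orsellinate
Product: 4 methyl haematommate (methyl 3-formyl-2,4-dihydroxy-6-methylbenzoate)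
Conditions: Cl2CHOCH3 (1.2 eq), TiCl4 (2.5 eq), CH2Cl2, −10 → 20 °C; aq. HCl; recrystallisation
Reagents that add atoms: dichloromethyl methyl ether COC(Cl)Cl; water O
Why: Rieche formylation, in which titanium phenoxide chelation and double ortho activation direct the electrophile to C-3 between the two hydroxyl groups; the minor 5-formyl isomer is removed by crystallisation.

Step 3
Reactants: 4 methyl haematommate
Product: 5 haematommic acid (3-formyl-2,4-dihydroxy-6-methylbenzoic acid)
Conditions: KOH (4 M aq., 8 eq), 60 °C, Ar, 6 h; then 2 M HCl, 0 °C, pH 2; used at once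
Reagents that add atoms: potassium hydroxide [K+].[OH-]
Why: ester saponification of the hindered salicylate at the phenoxide stage, where neither decarboxylation nor aldehyde disproportionation occurs, followed by cold acidification to avoid decarboxylation of the free acid.

Step 4
Reactants: 5 haematommic acid
Product: 7 4-[(tert-butyldimethylsilyl)oxy]-3-formyl-2-hydroxy-6-methylbenzoic acid, via bis-silyl derivative 6 (not isolated)
Conditions: t-BuMe2SiCl (2.2 eq), imidazole (4.5 eq), DMF, 0 → 20 °C; then AcOH/THF/H2O (1:4:1), 0 °C
Reagents that add atoms: tert-butyldimethylsilyl chloride CC(C)(C)[Si](C)(C)Cl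
Why: silylation of the carboxyl group and of the less hindered 4-OH (the 2-OH is chelated and flanked by two carbonyl groups), then selective hydrolysis of the labile silyl ester; the remaining silyl ether leaves ring A with only one chelated phenol so that ring B alone is oxidised in step 9.

Step 5
Reactants: 4 methyl haematommate
Product: 9 methyl 2,4-diacetoxy-3-(acetoxymethyl)-6-methylbenzoate, via benzylic alcohol 8 (not isolated)
Conditions: NaBH4 (1.0 eq), THF/MeOH (10:1), 0 °C; AcOH quench, evaporation; then Ac2O (6 eq), pyridine, 4-(dimethylamino)pyridine (5 mol %), 0 → 20 °C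
Reagents that add atoms: acetic anhydride CC(=O)OC(C)=O
Why: hydride reduction of the chelated aldehyde (the hindered ester is untouched) followed by immediate peracetylation, which traps the sensitive 2,6-dihydroxybenzyl alcohol 8, installs the acetate of the target and deactivates the ring for step 6.

Step 6
Reactants: 9 methyl 2,4-diacetoxy-3-(acetoxymethyl)-6-methylbenzoate
Product: 10 methyl 2,4-diacetoxy-3-(acetoxymethyl)-6-(dibromomethyl)benzoate
Conditions: N-bromosuccinimide (2.3 eq), azobisisobutyronitrile (5 mol %), PhCF3, 95 °C
Reagents that add atoms: N-bromosuccinimide O=C1CCC(=O)N1Br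
Why: Wohl–Ziegler radical bromination; the acyloxy groups suppress ring bromination, and the unhindered 6-methyl group is dibrominated in preference to the electron-poor, doubly flanked acetoxymethyl CH2.

Step 7
Reactants: 10 methyl 2,4-diacetoxy-3-(acetoxymethyl)-6-(dibromomethyl)benzoate
Product: 12 (±)-(3,5,7-trihydroxy-1-oxo-1,3-dihydroisobenzofuran-6-yl)methyl acetate (ring B lactol, racemic at C-3), via lactol diacetate 11 (not isolated)
Conditions: AgOAc (2.2 eq), AcOH/H2O (9:1), 60 °C; then p-TsOH·H2O (0.3 eq), 70 °C
Reagents that add atoms: water O
Why: silver-assisted solvolysis of the gem-dibromide with participation of the ortho ester gives the 3-hydroxyphthalide 11 (racemic), and acid-catalysed hydrolysis then frees the two phenols while the benzylic acetate, which can only exchange with the acetic acid solvent, is retained.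

Step 8
Reactants: 7 4-[(tert-butyldimethylsilyl)oxy]-3-formyl-2-hydroxy-6-methylbenzoic acid; 12 ring B lactol
Product: 13 (±)-{4-[4-(tert-butyldimethylsilyloxy)-3-formyl-2-hydroxy-6-methylbenzoyl]-3,5,7-trihydroxy-1-oxo-1,3-dihydroisobenzofuran-6-yl}methyl acetate (benzophenone)
Conditions: (CF3CO)2O (5 eq), CF3CO2H/CH2Cl2 (1:4), 0 → 20 °C, 24 h; then NaH2PO4/Na2HPO4 buffer (pH 7)/THF, 20 °C
Reagents that add atoms: none
Why: Friedel–Crafts acylation, in which the di-ortho-substituted acid is activated by the anhydride to its acylium ion and attacks C-4 of 12, the only unsubstituted ring carbon (ortho to 5-OH, para to the chelated 7-OH); the electron-poor lactol carbon and the acetoxymethyl group do not ionise in this medium.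

Step 9
Reactants: 13 benzophenone
Product: 15 (±)-ring A O-(tert-butyldimethylsilyl) galbinic acid (depsidone; lactol carbon racemic), via spiro-grisadienedione 14 (not isolated)
Conditions: PhI(OAc)2 (1.05 eq), (CF3)2CHOH/CH2Cl2 (1:4), 0 °C, 30 min; then 40 °C, 3 h
Reagents that add atoms: none
Why: the trivalent iodine reagent oxidises the free resorcinol of ring B and the chelated ring A phenol closes onto the ipso carbon (5-exo oxidative dearomatising spirocyclisation) to give 14, whose enolic oxygen ortho to the spiro carbon then attacks the adjacent furanone carbonyl with C–C cleavage and rearomatisation of ring B; this stepwise polar acyl C→O shift expands the five-membered furanone to the seven-membered lactone (grisadienedione–depsidone rearrangement).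

Step 10
Reactants: 15 (±)-ring A O-TBS galbinic acid
Product: 16 lactol O-triphenylsilyl, ring A O-TBS galbinic acid (single enantiomer; lactol carbon has the spatial arrangement of the target, CIP descriptor R because O–Si outranks the ring oxygen)
Conditions: Ph3SiCl (1.3 eq), benzotetramisole (C15H12N2S, 2-phenyl-2,3-dihydroimidazo[2,1-b][1,3]benzothiazole, 10 mol %, antipode chosen to give (R)-16), i-Pr2NEt (1.5 eq), THF, 4 Å sieves, −40 °C
Reagents that add atoms: triphenylsilyl chloride Cl[Si](c1ccccc1)(c1ccccc1)c1ccccc1
Why: Proposed new method: dynamic kinetic resolution of a 3-hydroxyphthalide by catalytic enantioselective O-silylation, in which the isothiourea attacks Ph3SiCl to form a chiral N-silyl isothiouronium ion, π-stacking of the phthalide arene on this cation makes silyl transfer to the (S)-lactol faster, and the slow enantiomer racemises through amine-promoted ring–chain tautomerism (lactol ⇌ 2-formylbenzoate) so that all material funnels to one configurationally locked silyl acetal, which sets the only stereocentre; the closest known reaction types are the isothiourea-catalysed silylative kinetic resolution of cyclic benzylic alcohols with Ph3SiCl and the acylative dynamic kinetic resolution of lactols by chiral nucleophilic catalysts.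

Step 11
Reactants: 16 bis-silylated galbinic acid
Product: 17 galbinic acid, (S) at the lactol carbon
Conditions: HF·pyridine (10 eq), pyridine/THF, −20 → 0 °C; NaH2PO4/Na2HPO4 buffer (pH 7), 0 °C; product kept cold
Reagents that add atoms: none
Why: fluoride-driven desilylation of the silyl acetal and of the aryl silyl ether; the C–O bond at the stereocentre is never broken and the oxygen is released as the neutral hydroxyl in a weakly acidic medium, so the ring-opening lactol alkoxide is avoided and the configuration set in step 10 is retained.

## Compound list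

1 | methyl acetoacetate | CC(=O)CC(=O)OC | starting material
2 | methyl 3,5,7-trioxooctanoate | CC(=O)CC(=O)CC(=O)CC(=O)OC | intermediate (not isolated)
3 | methyl orsellinate (methyl 2,4-dihydroxy-6-methylbenzoate) | COC(=O)c1c(C)cc(O)cc1O | intermediate
4 | methyl haematommate (methyl 3-formyl-2,4-dihydroxy-6-methylbenzoate) | COC(=O)c1c(C)cc(O)c(C=O)c1O | intermediate
5 | haematommic acid | OC(=O)c1c(C)cc(O)c(C=O)c1O | intermediate
6 | tert-butyldimethylsilyl 4-[(tert-butyldimethylsilyl)oxy]-3-formyl-2-hydroxy-6-methylbenzoate | CC(C)(C)[Si](C)(C)OC(=O)c1c(C)cc(O[Si](C)(C)C(C)(C)C)c(C=O)c1O | intermediate (not isolated)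
7 | 4-[(tert-butyldimethylsilyl)oxy]-3-formyl-2-hydroxy-6-methylbenzoic acid | OC(=O)c1c(C)cc(O[Si](C)(C)C(C)(C)C)c(C=O)c1O | intermediate
8 | methyl 2,4-dihydroxy-3-(hydroxymethyl)-6-methylbenzoate | COC(=O)c1c(C)cc(O)c(CO)c1O | intermediate (not isolated)
9 | methyl 2,4-diacetoxy-3-(acetoxymethyl)-6-methylbenzoate | COC(=O)c1c(C)cc(OC(C)=O)c(COC(C)=O)c1OC(C)=O | intermediate
10 | methyl 2,4-diacetoxy-3-(acetoxymethyl)-6-(dibromomethyl)benzoate | COC(=O)c1c(C(Br)Br)cc(OC(C)=O)c(COC(C)=O)c1OC(C)=O | intermediate
11 | (±)-[5,7-diacetoxy-3-hydroxy-1-oxo-1,3-dihydroisobenzofuran-6-yl]methyl acetate | CC(=O)OCc1c(OC(C)=O)cc2C(O)OC(=O)c2c1OC(C)=O | intermediate (not isolated)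
12 | (±)-(3,5,7-trihydroxy-1-oxo-1,3-dihydroisobenzofuran-6-yl)methyl acetate | CC(=O)OCc1c(O)cc2C(O)OC(=O)c2c1O | intermediate
13 | (±)-{4-[4-(tert-butyldimethylsilyloxy)-3-formyl-2-hydroxy-6-methylbenzoyl]-3,5,7-trihydroxy-1-oxo-1,3-dihydroisobenzofuran-6-yl}methyl acetate | CC(=O)OCc1c(O)c(C(=O)c3c(C)cc(O[Si](C)(C)C(C)(C)C)c(C=O)c3O)c2C(O)OC(=O)c2c1O | intermediate
14 | spiro-grisadienedione: ring A benzofuran-3(2H)-one (4-methyl, 6-silyloxy, 7-formyl) joined through spiro C-2 to the ring B cyclohexadienone (2'-oxo, 3'-acetoxymethyl, 4'-hydroxy, 5',6'-fused 5-hydroxyfuran-2(5H)-one); racemic mixture of diastereomers | O=C1c2c(C)cc(O[Si](C)(C)C(C)(C)C)c(C=O)c2OC13C(=O)C(COC(C)=O)=C(O)C4=C3C(O)OC4=O | intermediate (not isolated)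
15 | (±)-galbinic acid ring A tert-butyldimethylsilyl ether (phenol ortho to CHO silylated; lactol racemic) | CC(=O)OCc1c(O)c2c(c3c1OC(=O)c1c(C)cc(O[Si](C)(C)C(C)(C)C)c(C=O)c1O3)C(O)OC2=O | intermediate
16 | galbinic acid ring A tert-butyldimethylsilyl ether, lactol O-triphenylsilyl ether; lactol carbon R by CIP, same spatial arrangement as in 17 | CC(=O)OCc1c(O)c2c(c3c1OC(=O)c1c(C)cc(O[Si](C)(C)C(C)(C)C)c(C=O)c1O3)[C@@H](O[Si](c1ccccc1)(c1ccccc1)c1ccccc1)OC2=O | intermediate
17 | galbinic acid, (S) at the lactol carbon | CC(=O)OCc1c(O)c2c(c3c1OC(=O)c1c(C)cc(O)c(C=O)c1O3)[C@@H](O)OC2=O | target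

## Step count and risks

Total steps: 11. Longest linear sequence: 9 (steps 1, 2, 5, 6, 7, 8, 9, 10, 11); steps 3 and 4 form the ring A branch from 4.

The three steps most likely to fail:

Step 8 (Friedel–Crafts union). The risks are O-acylation instead of C-acylation, acid-induced ionisation of the acetoxymethyl group, and alkylation of a second ring B molecule by the lactol. The fallback sets out from 7 and 12 and returns at 13. The unchelated 5-OH of 12 is esterified with 7 ((CF3CO)2O, toluene, 20 °C, the usual depside esterification) to give the depside ester F1. F1 is then irradiated (300 nm, degassed MeCN); in this photo-Fries rearrangement the acyl–oxygen bond homolyses and the radical pair recombines at the only free ortho carbon, C-4, under neutral conditions, giving 13.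

Step 9 (oxidative spirocyclisation and ring expansion). The risks are that the acyl shift of 14 is slow or that the enolised dienone loses acetate before it rearranges. The fallback sets out from 13 and returns at 15. Compound 13 is oxidised with PhI(OAc)2 in wet MeCN buffered with NaOAc at 0 °C; water adds to the furanone carbonyl of 14 and retro-Claisen cleavage, driven by aromatisation of ring B, gives the diaryl ether seco acid F2. The seven-membered lactone is then closed in a separate operation with N-(3-dimethylaminopropyl)-N'-ethylcarbodiimide hydrochloride in dilute CH2Cl2 at 0 °C, giving 15.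

Step 10 (proposed dynamic kinetic silylation). The risks are low selectivity, lactol racemisation that is too slow at −40 °C, and an uncatalysed racemic background silylation through the open carboxylate. The fallback uses known chemistry, sets out from 15 and returns at 16. Compound 15 is silylated without a chiral catalyst (Ph3SiCl, imidazole, DMF, 0 °C) to give the racemic silyl acetal F3, which is configurationally stable. Its enantiomers are separated by preparative HPLC on a chiral stationary phase (amylose tris(3,5-dimethylphenylcarbamate)); the enantiomer identical with 16 goes on to step 11. The other enantiomer is desilylated with HF·pyridine back to 15, which racemises and is recycled.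

## Further compounds

F1 | step 8 | (±)-6-(acetoxymethyl)-3,7-dihydroxy-1-oxo-1,3-dihydroisobenzofuran-5-yl 4-[(tert-butyldimethylsilyl)oxy]-3-formyl-2-hydroxy-6-methylbenzoate (depside ester) | CC(=O)OCc1c(OC(=O)c3c(C)cc(O[Si](C)(C)C(C)(C)C)c(C=O)c3O)cc2C(O)OC(=O)c2c1O
F2 | step 9 | (±)-2-{[6-(acetoxymethyl)-3,5,7-trihydroxy-1-oxo-1,3-dihydroisobenzofuran-4-yl]oxy}-4-[(tert-butyldimethylsilyl)oxy]-3-formyl-6-methylbenzoic acid (seco acid) | CC(=O)OCc1c(O)c2C(=O)OC(O)c2c(Oc3c(C=O)c(O[Si](C)(C)C(C)(C)C)cc(C)c3C(=O)O)c1O
F3 | step 10 | (±)-galbinic acid ring A tert-butyldimethylsilyl ether, lactol O-triphenylsilyl ether (racemic silyl acetal) | CC(=O)OCc1c(O)c2c(c3c1OC(=O)c1c(C)cc(O[Si](C)(C)C(C)(C)C)c(C=O)c1O3)C(O[Si](c1ccccc1)(c1ccccc1)c1ccccc1)OC2=O
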